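## Retrosynthetic overview

1. Esters last: the C3 senecioate and C9 tiglate come from acylation of two secondary hydroxyls that are created at different times and kept apart by one TBS group.
2. Ring B: the C9–OH and the trans ring fusion (C10–H) arise together by dissolving-metal reduction of a Δ9(10)-8-enone and oxidation of the resulting enolate; the C7 isopropenyl comes from α'-aldol addition to acetone and dehydration.
3. Ring A: the C3–OH and C4–H come from α-face hydroboration of a Δ3 olefin; the C4 methyl comes from enol triflate/cuprate coupling at the C4 ketone.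
4. No ring is formed in the route: both rings and the C5 quaternary stereocentre are bought as (S)-Wieland–Miescher ketone, with its enone masked as a dithiolane while ring A is built.

Convention and assumption: positions use eremophilane numbering (C1–C10 decalin, CH3 on C4 and C5, side chain on C7; β = face of the C5 methyl). (S)-Wieland–Miescher ketone, tigloyl chloride and 3-methylbut-2-enoyl chloride are taken as purchasable.

## Route

Step 1
Reactants: 1 (S)-Wieland–Miescher ketone
Product: 2 (S)-Wieland–Miescher ketone with the enone carbonyl (C8) as its 1,3-dithiolane; C4 ketone free, Δ9(10) retained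
Conditions: HSCH2CH2SH, TsOH (cat.), AcOH, rt
Reagents that add atoms: ethane-1,2-dithiol, SCCS
Why: Acid-catalysed thioketalisation of this diketone is chemoselective for the conjugated carbonyl and does not move the double bond, so the hindered C4 ketone is left free.

Step 2
Reactants: 2 dithiolane ketone
Product: 3 C4 enol triflate (Δ3) of 2
Conditions: KHMDS, THF, −78 °C; PhNTf2, −78 → 0 °C
Reagents that add atoms: N-phenylbis(trifluoromethanesulfonimide), O=S(=O)(N(c1ccccc1)S(=O)(=O)C(F)(F)F)C(F)(F)F
Why: Enolate O-triflation; the C4 ketone can enolise only towards C3 because C5 is quaternary, so a single enol triflate forms.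

Step 3
Reactants: 3 enol triflate
Product: 4 4-methyl-Δ3,Δ9(10)-diene 8-dithiolane
Conditions: Me2CuLi (MeLi, CuI), THF, −20 → 0 °C
Reagents that add atoms: lithium dimethylcuprate, [Li+].C[Cu-]C (from methyllithium, C[Li], and CuI)
Why: McMurry–Scott cuprate cross-coupling of an enol triflate replaces OTf by CH3 with retention of the olefin position, and the cuprate does not touch the dithiolane.

Step 4
Reactants: 4 diene dithiolane
Product: 5 3α-hydroxy-4β,5β-dimethyl-Δ9(10)-ene 8-dithiolane
Conditions: BH3·THF (1.1 equiv), THF, 0 °C → rt; NaOH, H2O2, 0 °C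
Reagents that add atoms: hydrogen peroxide, OO
Why: Brown hydroboration–oxidation; boron adds to the less substituted C3 syn to H at C4 from the α-face, anti to the angular C5 methyl, which sets 3α-OH and 4β-CH3, while the Δ9(10) olefin next to the spiro-dithiolane reacts much more slowly.

Step 5
Reactants: 5 alcohol
Product: 6 3α-TBS ether of 5
Conditions: TBSCl, imidazole, DMF, rt
Reagents that add atoms: tert-butyldimethylsilyl chloride, CC(C)(C)[Si](C)(C)Cl
Why: Silyl ether protection of the only hydroxyl, so that the later C9–OH can be acylated separately; the ether survives LDA and Li/NH3.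

Step 6
Reactants: 6 TBS ether dithiolane
Product: 7 (4aR,5R,6R)-6-(tert-butyldimethylsilyloxy)-4a,5-dimethyl-4,4a,5,6,7,8-hexahydronaphthalen-2(3H)-one (3α-TBSO Δ9(10)-8-enone)
Conditions: MeI, CaCO3, MeCN/H2O (4:1), 55 °C
Reagents that add atoms: water, O
Why: Alkylative dethioketalisation (S-methylation then hydrolysis) under neutral conditions returns the conjugated enone without disturbing the TBS ether.

Step 7
Reactants: 7 enone; 8 acetone
Product: 9 7α-(2-hydroxypropan-2-yl) derivative of 7
Conditions: LDA, THF, −78 °C; acetone, −78 °C; NH4Cl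
Reagents that add atoms: none
Why: Kinetic α'-deprotonation of the enone gives the cross-conjugated C7 enolate, whose aldol addition to acetone places the substituent pseudo-equatorial (7α, anti to the C5 methyl), which is also the thermodynamic arrangement at this epimerisable centre.

Step 8
Reactants: 9 aldol adduct
Product: 10 3α-TBSO-eremophila-9,11-dien-8-one (7α-isopropenyl enone)
Conditions: SOCl2, pyridine, CH2Cl2, −20 → 0 °C
Reagents that add atoms: none
Why: Dehydration by E2 elimination of the tertiary chlorosulfite in pyridine removes a methyl hydrogen (six available, unhindered) in preference to the single C7–H, giving the non-conjugated isopropenyl group.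

Step 9
Reactants: 10 isopropenyl enone
Product: 12 3α-TBSO-9α-hydroxy-10αH-eremophil-11-en-8-one, via lithium enolate 11 (not isolated)
Conditions: Li, NH3/THF, t-BuOH (1 equiv), −78 °C; isoprene; −NH3; Davis oxaziridine, THF, −78 °C; NH4Cl
Reagents that add atoms: 3-phenyl-2-(phenylsulfonyl)oxaziridine, O=S(=O)(c1ccccc1)N1OC1c1ccccc1
Why: Stork dissolving-metal enone reduction protonates C10 axially to give the trans-decalin (10α-H) and the regiodefined Δ8(9) enolate, and Davis α-hydroxylation attacks C9 from the α-face, away from the 1,3-diaxial C5 methyl, giving the equatorial 9α-OH.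

Step 10
Reactants: 12 hydroxy ketone; 13 tigloyl chloride ((E)-2-methylbut-2-enoyl chloride)
Product: 14 3α-TBSO-9α-tigloyloxy-10αH-eremophil-11-en-8-one
Conditions: pyridine, DMAP (cat.), CH2Cl2, 0 °C → rt
Reagents that add atoms: none
Why: DMAP-catalysed acylation of the only free hydroxyl; the (E)-tiglate is the stable geometric isomer and C9 stays equatorial.

Step 11
Reactants: 14 silyl ether
Product: 15 3α-hydroxy-9α-tigloyloxy-10αH-eremophil-11-en-8-one
Conditions: HF·pyridine, THF/pyridine, 0 °C → rt
Reagents that add atoms: none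
Why: Fluoride desilylation in a buffered, non-basic medium frees the C3–OH without acyl migration or conjugation of the β,γ-unsaturated ketone.

Step 12
Reactants: 15 alcohol; 16 3-methylbut-2-enoyl chloride (senecioyl chloride)
Product: 17 target, (3R,4R,5R,7S,9S,10R)-3α-(3-methylbut-2-enoyloxy)-9α-[(E)-2-methylbut-2-enoyloxy]-10αH-eremophil-11-en-8-one
Conditions: pyridine, DMAP (cat.), CH2Cl2, 0 °C → rt
Reagents that add atoms: none
Why: Acylation of the remaining secondary hydroxyl; pyridine rather than a trialkylamine avoids the vinylketene pathway that would deconjugate the senecioate.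

## Compound list

1 | (S)-(+)-Wieland–Miescher ketone, (8aS)-8a-methyl-3,4,8,8a-tetrahydronaphthalene-1,6(2H,7H)-dione | C[C@]12CCC(=O)C=C1CCCC2=O | starting material
2 | (S)-Wieland–Miescher ketone 8-(1,3-dithiolane), C4 ketone free | C1C[C@]2(C)C(=O)CCCC2=CC13SCCS3 | intermediate
3 | C4 enol triflate (Δ3, Δ9(10)) 8-dithiolane | C1C[C@]2(C)C(OS(=O)(=O)C(F)(F)F)=CCCC2=CC13SCCS3 | intermediate
4 | 4-methyl-Δ3,Δ9(10)-diene 8-dithiolane | C1C[C@]2(C)C(C)=CCCC2=CC13SCCS3 | intermediate
5 | 3α-hydroxy-4β,5β-dimethyl-Δ9(10)-ene 8-dithiolane | C1C[C@]2(C)[C@@H](C)[C@H](O)CCC2=CC13SCCS3 | intermediate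
6 | 3α-TBS ether of 5 | C1C[C@]2(C)[C@@H](C)[C@H](O[Si](C)(C)C(C)(C)C)CCC2=CC13SCCS3 | intermediate
7 | (4aR,5R,6R)-6-(tert-butyldimethylsilyloxy)-4a,5-dimethyl-4,4a,5,6,7,8-hexahydronaphthalen-2(3H)-one | C1C[C@]2(C)[C@@H](C)[C@H](O[Si](C)(C)C(C)(C)C)CCC2=CC1=O | intermediate
8 | acetone | CC(C)=O | starting material
9 | 7α-(2-hydroxypropan-2-yl)-3α-TBSO Δ9(10)-8-enone | CC(C)(O)[C@@H]1C[C@]2(C)[C@@H](C)[C@H](O[Si](C)(C)C(C)(C)C)CCC2=CC1=O | intermediate
10 | 3α-TBSO-eremophila-9,11-dien-8-one | C=C(C)[C@@H]1C[C@]2(C)[C@@H](C)[C@H](O[Si](C)(C)C(C)(C)C)CCC2=CC1=O | intermediate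
11 | lithium Δ8(9)-enolate, 3α-TBSO-10αH-eremophila-8,11-dien-8-olate | C=C(C)[C@@H]1C[C@]2(C)[C@@H](C)[C@H](O[Si](C)(C)C(C)(C)C)CC[C@H]2C=C1O[Li] | intermediate (not isolated)
12 | 3α-TBSO-9α-hydroxy-10αH-eremophil-11-en-8-one | C=C(C)[C@@H]1C[C@]2(C)[C@@H](C)[C@H](O[Si](C)(C)C(C)(C)C)CC[C@H]2[C@H](O)C1=O | intermediate
13 | tigloyl chloride, (E)-2-methylbut-2-enoyl chloride | C/C=C(\C)C(=O)Cl | starting material
14 | 3α-TBSO-9α-tigloyloxy-10αH-eremophil-11-en-8-one | C=C(C)[C@@H]1C[C@]2(C)[C@@H](C)[C@H](O[Si](C)(C)C(C)(C)C)CC[C@H]2[C@H](OC(=O)/C(C)=C/C)C1=O | intermediate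
15 | 3α-hydroxy-9α-tigloyloxy-10αH-eremophil-11-en-8-one | C=C(C)[C@@H]1C[C@]2(C)[C@@H](C)[C@H](O)CC[C@H]2[C@H](OC(=O)/C(C)=C/C)C1=O | intermediate
16 | 3-methylbut-2-enoyl chloride (senecioyl chloride) | CC(C)=CC(=O)Cl | starting material
17 | target CNP0164025.1, (3R,4R,5R,7S,9S,10R) | C=C(C)[C@@H]1C[C@]2(C)[C@@H](C)[C@H](OC(=O)C=C(C)C)CC[C@H]2[C@H](OC(=O)/C(C)=C/C)C1=O | target

## Step count and risks

Total steps: 12. Longest linear sequence: 12 (fully linear from 1).

The three steps most likely to fail are 4, 8 and 9.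

Step 4 (chemoselective hydroboration of the Δ3 olefin beside the Δ9(10) olefin and the dithiolane). The fallback sets out from 2 and comes back at 6, and needs no hydroboration. The potassium enolate of 2 (KHMDS, THF, −78 °C) is hydroxylated with Davis oxaziridine from the α-face to give the 3α-hydroxy-4-ketone F1. Silylation (TBSCl, imidazole) gives the silyl ether F2. Wittig methylenation of the hindered ketone (Ph3P=CH2, toluene, 90 °C) gives the 4-methylene compound F3. Diimide (TsNHNH2, NaOAc, aqueous DME, reflux) is sulfur-tolerant and reduces only the exocyclic 1,1-disubstituted olefin, from the α-face opposite the angular methyl, which gives the 4β-methyl compound 6.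

Step 8 (isopropenyl versus conjugated isopropylidene on dehydration). The fallback sets out from 7 and comes back at 10, using a regiospecific Peterson elimination in place of alcohol dehydration. The C7 enolate of 7 (LDA, then anhydrous CeCl3, THF, −78 °C) is added to 1-(trimethylsilyl)propan-2-one to give the β-hydroxysilane F4 as a mixture at the carbinol carbon. BF3·OEt2 in CH2Cl2 at −40 °C then eliminates Me3Si/OH, which can only place the double bond towards the CH2 that carried silicon, giving 10.

Step 9 (one-pot reduction and hydroxylation; lithium enolates can be poor partners for the oxaziridine). The fallback sets out from 10 and comes back at 12. After the same Li/NH3 reduction the enolate is trapped with TMSCl/Et3N and isolated as the trimethylsilyl enol ether F5. Rubottom oxidation (mCPBA 1.0 equiv, NaHCO3, hexane/CH2Cl2, −20 °C; then citric acid, MeOH) epoxidises the electron-rich enol ether from the α-face much faster than the isopropenyl group, and gives 12 after silyl loss.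

## Further compounds

F1 | step 4 | 3α-hydroxy-4-ketone 8-dithiolane (Δ9(10)) | C1C[C@]2(C)C(=O)[C@H](O)CCC2=CC13SCCS3
F2 | step 4 | 3α-TBSO-4-ketone 8-dithiolane | C1C[C@]2(C)C(=O)[C@H](O[Si](C)(C)C(C)(C)C)CCC2=CC13SCCS3
F3 | step 4 | 3α-TBSO-4-methylene 8-dithiolane | C1C[C@]2(C)C(=C)[C@H](O[Si](C)(C)C(C)(C)C)CCC2=CC13SCCS3
F4 | step 8 | 7α-[2-hydroxy-1-(trimethylsilyl)propan-2-yl]-3α-TBSO Δ9(10)-8-enone (mixture at the carbinol carbon) | CC(O)(C[Si](C)(C)C)[C@@H]1C[C@]2(C)[C@@H](C)[C@H](O[Si](C)(C)C(C)(C)C)CCC2=CC1=O
F5 | step 9 | 8-trimethylsilyloxy-3α-TBSO-10αH-eremophila-8,11-diene | C=C(C)[C@@H]1C[C@]2(C)[C@@H](C)[C@H](O[Si](C)(C)C(C)(C)C)CC[C@H]2C=C1O[Si](C)(C)C
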